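**Target:** (3R,7R)-3,7-dimethyl-6,8-dioxo-3,4,7,8-tetrahydro-6H-isochromen-7-yl (9Z,12Z)-octadeca-9,12-dienoate (CNP0260084.1); CIP analysis of the given SMILES gives 3R,7R.

## Retrosynthetic overview

1. The last bond is the C7–O ester: tertiary alcohol (3R,7R)-7-hydroxy-3,7-dimethyl-3,4-dihydro-6H-isochromene-6,8(7H)-dione plus linoleoyl chloride.
2. The carbocycle (second ring) closes by aldol condensation C5→C4a of a pyranonyl 2-hydroxy-2-methyl-1,3-diketone. That ketol comes from a catalytic enantioselective 1,2-methyl shift (tertiary α-ketol rearrangement) of the isomeric Me2C(OH)–CO–CO–pyranone; the shift sets C7.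
3. The 1,2-diketone comes from ketohydroxylation of a prenyl-type enone. The dihydropyranone (first ring) comes from a δ-hydroxy-β-diketone and DMF-DMA (C1). The β-diketone comes from mesityl oxide enolate and (R)-β-butyrolactone, which supplies C3.
4. Linoleic acid: Lindlar reduction of octadeca-9,12-diynoic acid, from Cu-mediated coupling of dec-9-yn-1-ol (propargyl alcohol + 1-bromoheptane, then alkyne zipper) with oct-2-ynyl tosylate (hept-1-yne + CH2O), then Jones oxidation.
5. Ring order: 2,3-dihydro-4H-pyran-4-one first, cyclohexadienedione second; no protecting groups.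

Assumption: a step is one flask operation ending in one work-up, all starting materials are catalogue compounds, and in step 4 the ligand enantiomer is the one that delivers the 7R sense, the first run settling the choice.

## Route

Step 1
Reactants: 1 4-methylpent-3-en-2-one (mesityl oxide); 2 (4R)-4-methyloxetan-2-one ((R)-β-butyrolactone)
Product: 4 (8R)-8-hydroxy-2-methylnon-2-ene-4,6-dione, via lithium 4-methylpenta-1,3-dien-2-olate 3 (not isolated)
Conditions: LDA (2.2 equiv), THF, −78 °C, 1 (2.2 equiv); then 2 (1.0 equiv), −78 → −40 °C; aq. NH4Cl; used crude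
Reagents that add atoms: none
Why: Kinetic α′-deprotonation of mesityl oxide gives the cross-conjugated enolate, a hard nucleophile that attacks the strained lactone at the acyl carbon (Claisen-type acylation, acyl–O cleavage), so the C–O stereocentre of 2 is carried over untouched as the future C3 (R), and the second equivalent of enolate deprotonates the β-diketone and prevents over-addition.

Step 2
Reactants: 4 (8R)-8-hydroxy-2-methylnon-2-ene-4,6-dione
Product: 6 (2R)-2-methyl-5-(3-methylbut-2-enoyl)-2,3-dihydro-4H-pyran-4-one, via aminomethylene diketone 5 (not isolated)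
Conditions: Me2NCH(OMe)2 (1.2 equiv), toluene, rt; then AcOH (2 equiv), 50 °C
Reagents that add atoms: N,N-dimethylformamide dimethyl acetal, COC(OC)N(C)C
Why: The active methylene condenses with DMF-DMA (aminomethylenation) and the δ-hydroxyl then displaces dimethylamine by 6-ring addition–elimination at the enaminone carbon, the standard 3-acyl-4-pyranone annulation, which forms the pyran ring without touching the stereocentre.

Step 3
Reactants: 6 (2R)-2-methyl-5-(3-methylbut-2-enoyl)-2,3-dihydro-4H-pyran-4-one
Product: 7 3-hydroxy-3-methyl-1-[(2R)-2-methyl-4-oxo-3,4-dihydro-2H-pyran-5-yl]butane-1,2-dione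
Conditions: RuCl3·xH2O (2 mol%), Oxone (2.5 equiv), NaHCO3 (3 equiv), EtOAc/MeCN/H2O (6:6:1), 0 °C → rt
Reagents that add atoms: potassium peroxymonosulfate (Oxone), [K+].[O-]S(=O)(=O)OO
Why: RuO4-catalysed ketohydroxylation of a trisubstituted alkene can only give the tertiary alcohol/ketone regioisomer, and the electrophilic oxidant prefers the isopropylidene enone over the doubly acyl-substituted, electron-poor enol ether of the pyranone.

Step 4
Reactants: 7 3-hydroxy-3-methyl-1-[(2R)-2-methyl-4-oxo-3,4-dihydro-2H-pyran-5-yl]butane-1,2-dione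
Product: 9 (3R,7R)-7-hydroxy-3,7-dimethyl-3,4-dihydro-6H-isochromene-6,8(7H)-dione, via rearranged triketol 8 (not isolated)
Conditions: Cu(OTf)2 (10 mol%), t-Bu-box (12 mol%, whichever enantiomer delivers 7R), 4 Å MS, DCE, 40 °C; then TsOH·H2O (0.2 equiv), 50 °C
Reagents that add atoms: none
Why: Proposed new method: the chiral Cu(II)–bisoxazoline chelates the 1,2-dicarbonyl and the carbinol O–H pushes one of its two methyl groups suprafacially onto the activated adjacent carbonyl (tertiary α-ketol/acyloin 1,2-methyl shift, downhill because a 1,2-diketone is traded for a 1,3-diketone), the ligand choosing which methyl and hence which carbonyl face, so the 7R carbinol is set under catalyst control while C3 is untouched; the new methyl ketone then closes onto the pyranone carbonyl by acid-catalysed intramolecular aldol condensation (6-ring, irreversible dehydration), which forms the carbocycle and drains the ketol equilibrium; the closest known reaction type is the chiral-Lewis-acid (Cu–box, Sc– or Ni–N,N′-dioxide) catalysed enantioselective acyloin rearrangement of β-hydroxy-α-dicarbonyl compounds by ring-expanding alkyl or aryl shift, together with the Mg-dependent enzymatic acetolactate methyl shift, whereas a catalytic enantioselective methyl shift on a gem-dimethylcarbinol 1,2-diketone has not been shown.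

Step 5
Reactants: 10 prop-2-yn-1-ol; 11 1-bromoheptane
Product: 13 dec-2-yn-1-ol, via dilithium 3-oxidoprop-1-yn-1-ide 12 (not isolated)
Conditions: LiNH2 (2.2 equiv), NH3(l), −33 °C; then 11, THF; NH4Cl
Reagents that add atoms: none
Why: Double deprotonation gives the O,C-dianion, whose acetylide carbon alone is alkylated by the primary bromide (SN2 alkylation of a propargyl alcohol dianion).

Step 6
Reactants: 13 dec-2-yn-1-ol
Product: 14 dec-9-yn-1-ol
Conditions: KH (4 equiv), H2N(CH2)3NH2, rt; then 13, 0 °C → rt; H2O
Reagents that add atoms: none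
Why: Alkyne zipper isomerisation (KAPA): the triple bond walks along the chain by propargyl–allenyl proton shifts and is trapped irreversibly as the terminal acetylide at the end remote from the alkoxide.

Step 7
Reactants: 15 hept-1-yne
Product: 18 oct-2-yn-1-yl 4-methylbenzenesulfonate, via hept-1-yn-1-yllithium 16 (not isolated), via lithium oct-2-yn-1-olate 17 (not isolated)
Conditions: n-BuLi (1.05 equiv), THF, −78 °C; (CH2O)n (1.5 equiv), −78 °C → rt; then TsCl (1.1 equiv), −20 → 0 °C
Reagents that add atoms: formaldehyde (as paraformaldehyde), C=O; p-toluenesulfonyl chloride, Cc1ccc(cc1)S(Cl)(=O)=O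
Why: Acetylide addition to formaldehyde followed by O-sulfonylation of the lithium alkoxide in the same pot gives the primary propargylic tosylate without isolating the alcohol.

Step 8
Reactants: 14 dec-9-yn-1-ol; 18 oct-2-yn-1-yl 4-methylbenzenesulfonate
Product: 20 octadeca-9,12-diyn-1-ol, via 1-iodooct-2-yne 19 (not isolated)
Conditions: CuI (1.0 equiv), NaI (1.0 equiv), Cs2CO3 (1.0 equiv), DMF, rt
Reagents that add atoms: none
Why: Copper(I)-mediated sp–sp3 coupling of a terminal alkyne with a propargylic electrophile (in-situ Finkelstein activation) under carbonate conditions gives the skipped diyne without allene formation and tolerates the free hydroxyl.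

Step 9
Reactants: 20 octadeca-9,12-diyn-1-ol
Product: 21 octadeca-9,12-diynoic acid
Conditions: CrO3, H2SO4, H2O, acetone, 0 °C
Reagents that add atoms: water, O
Why: Jones oxidation takes the primary alcohol through the aldehyde hydrate to the acid under acidic conditions that do not isomerise the base-sensitive skipped diyne.

Step 10
Reactants: 21 octadeca-9,12-diynoic acid
Product: 22 (9Z,12Z)-octadeca-9,12-dienoic acid (linoleic acid)
Conditions: H2 (1 atm, 2.0 equiv uptake), Lindlar Pd/CaCO3–Pb, quinoline, EtOAc, rt
Reagents that add atoms: none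
Why: Lindlar semi-hydrogenation delivers H2 syn to each alkyne on the poisoned palladium surface and so sets both Z double bonds, with quinoline and monitored uptake stopping over-reduction.

Step 11
Reactants: 22 (9Z,12Z)-octadeca-9,12-dienoic acid; 9 (3R,7R)-7-hydroxy-3,7-dimethyl-3,4-dihydro-6H-isochromene-6,8(7H)-dione
Product: 24 (3R,7R)-3,7-dimethyl-6,8-dioxo-3,4,7,8-tetrahydro-6H-isochromen-7-yl (9Z,12Z)-octadeca-9,12-dienoate, via linoleoyl chloride 23 (not isolated)
Conditions: 22, (COCl)2 (1.2 equiv), DMF (cat.), CH2Cl2, 0 °C → rt, evaporate; then 9, DMAP (1.5 equiv), Et3N (2 equiv), CH2Cl2, 0 °C → rt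
Reagents that add atoms: none
Why: DMAP-catalysed nucleophilic acyl substitution acylates the hindered tertiary 7-OH without breaking a bond at C7, so 7R is retained, and the skipped diene and the vinylogous ester tolerate the mild tertiary-amine base.

## Compound list

1 | 4-methylpent-3-en-2-one (mesityl oxide) | CC(C)=CC(C)=O | starting material
2 | (4R)-4-methyloxetan-2-one ((R)-β-butyrolactone) | C[C@@H]1CC(=O)O1 | starting material
3 | lithium 4-methylpenta-1,3-dien-2-olate | [Li+].[O-]C(=C)C=C(C)C | intermediate (not isolated)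
4 | (8R)-8-hydroxy-2-methylnon-2-ene-4,6-dione | CC(C)=CC(=O)CC(=O)C[C@@H](C)O | intermediate
5 | (8R)-5-[(dimethylamino)methylidene]-8-hydroxy-2-methylnon-2-ene-4,6-dione | CC(C)=CC(=O)C(=CN(C)C)C(=O)C[C@@H](C)O | intermediate (not isolated)
6 | (2R)-2-methyl-5-(3-methylbut-2-enoyl)-2,3-dihydro-4H-pyran-4-one | C[C@@H]1CC(=O)C(=CO1)C(=O)C=C(C)C | intermediate
7 | 3-hydroxy-3-methyl-1-[(2R)-2-methyl-4-oxo-3,4-dihydro-2H-pyran-5-yl]butane-1,2-dione | C[C@@H]1CC(=O)C(=CO1)C(=O)C(=O)C(C)(C)O | intermediate
8 | (2R)-2-hydroxy-2-methyl-1-[(2R)-2-methyl-4-oxo-3,4-dihydro-2H-pyran-5-yl]butane-1,3-dione | CC(=O)[C@@](C)(O)C(=O)C1=CO[C@H](C)CC1=O | intermediate (not isolated)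
9 | (3R,7R)-7-hydroxy-3,7-dimethyl-3,4-dihydro-6H-isochromene-6,8(7H)-dione | O[C@]1(C)C(=O)C=C2C[C@@H](C)OC=C2C1=O | intermediate
10 | prop-2-yn-1-ol | OCC#C | starting material
11 | 1-bromoheptane | CCCCCCCBr | starting material
12 | dilithium 3-oxidoprop-1-yn-1-ide | [Li+].[Li+].[O-]CC#[C-] | intermediate (not isolated)
13 | dec-2-yn-1-ol | CCCCCCCC#CCO | intermediate
14 | dec-9-yn-1-ol | OCCCCCCCCC#C | intermediate
15 | hept-1-yne | CCCCCC#C | starting material
16 | hept-1-yn-1-yllithium | [Li+].[C-]#CCCCCC | intermediate (not isolated)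
17 | lithium oct-2-yn-1-olate | [Li+].[O-]CC#CCCCCC | intermediate (not isolated)
18 | oct-2-yn-1-yl 4-methylbenzenesulfonate | CCCCCC#CCOS(=O)(=O)c1ccc(C)cc1 | intermediate
19 | 1-iodooct-2-yne | CCCCCC#CCI | intermediate (not isolated)
20 | octadeca-9,12-diyn-1-ol | CCCCCC#CCC#CCCCCCCCCO | intermediate
21 | octadeca-9,12-diynoic acid | CCCCCC#CCC#CCCCCCCCC(=O)O | intermediate
22 | (9Z,12Z)-octadeca-9,12-dienoic acid (linoleic acid) | CCCCC/C=C\C/C=C\CCCCCCCC(=O)O | intermediate
23 | (9Z,12Z)-octadeca-9,12-dienoyl chloride (linoleoyl chloride) | CCCCC/C=C\C/C=C\CCCCCCCC(Cl)=O | intermediate (not isolated)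
24 | (3R,7R)-3,7-dimethyl-6,8-dioxo-3,4,7,8-tetrahydro-6H-isochromen-7-yl (9Z,12Z)-octadeca-9,12-dienoate (CNP0260084.1) | CCCCC/C=C\C/C=C\CCCCCCCC(=O)O[C@]1(C)C(=O)C=C2C[C@@H](C)OC=C2C1=O | target

## Step count and risks

Total steps: 11. Longest linear sequence: 6 steps (5 → 6 → 8 → 9 → 10 → 11).

**Step 4 (the proposed methyl-shift/aldol cascade) is the most likely to fail.** The catalyst may be held at the β-dicarbonyl site of the pyranone instead of the 1,2-dione, and the methyl discrimination may be poor. The free tertiary hydroxyl of 7 or 8 can also add to the enol-ether carbon and divert material into ring-switched pyrandione or 3(2H)-furanone isomers, and the aldol could close through the pyranone CH2 instead of the new methyl ketone. The fallback uses known chemistry only, sets out from 2 and returns to the route at 9. 3-Methylpentane-2,4-dione F1 is doubly deprotonated (NaH, then n-BuLi, THF, 0 °C) and acylated at its terminal carbon by 2. The resulting (8R)-8-hydroxy-3-methylnonane-2,4,6-trione F2 is not isolated but cyclised with aqueous KOH (aldol condensation and aromatisation of a 1,3,5-triketone) to 5-[(2R)-2-hydroxypropyl]-2-methylbenzene-1,3-diol F3. Vilsmeier–Haack formylation (POCl3, DMF; aqueous NaOAc) at either of the two equivalent ring positions gives 2,4-dihydroxy-6-[(2R)-2-hydroxypropyl]-3-methylbenzaldehyde F4. TFA in DCE closes F4 to (3R)-8-hydroxy-3,7-dimethyl-3,4-dihydro-6H-isochromen-6-one F5, which is oxidised in the same flask with IBX and catalytic Bu4NI (hydroxylative dearomatisation, as used for azaphilones). This gives 9 together with its epimer (3R,7S)-7-hydroxy-3,7-dimethyl-3,4-dihydro-6H-isochromene-6,8(7H)-dione F6, which is removed by chromatography; the two are diastereomers because C3 is fixed.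

**Step 3 (ketohydroxylation).** RuO4 may cleave the pyranone enol ether, and the peroxymonosulfate may cleave the newly formed 1,2-diketone. The fallback sets out from 6 and returns at 7. Dihydroxylation of the enone double bond (OsO4 cat., NMO, citric acid, t-BuOH/H2O) gives 2,3-dihydroxy-3-methyl-1-[(2R)-2-methyl-4-oxo-3,4-dihydro-2H-pyran-5-yl]butan-1-one F7 as a mixture at the new secondary carbinol. Its secondary alcohol is then oxidised with Dess–Martin periodinane (CH2Cl2, NaHCO3, rt), a non-peroxidic oxidant that does not cleave 1,2-diones, to give 7.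

**Step 1 (enolate acylation by the β-lactone).** The lactone may be opened at the alkyl carbon or oligomerise, and 4 cyclodehydrates to an isomeric dihydropyranone if it meets acid. The fallback sets out from 2 and returns at 4. The lactone 2 is opened with MeNH(OMe)·HCl and Me2AlCl (CH2Cl2, 0 °C) to (3R)-3-hydroxy-N-methoxy-N-methylbutanamide F8, an open-chain acyl donor that cannot react at the alkyl carbon and does not over-add. F8 is then treated with enolate 3 (3.2 equiv, THF, −78 → 0 °C; the first equivalent deprotonates the hydroxyl) to give 4 after NH4Cl work-up (acylation of a ketone enolate by a Weinreb amide).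

## Further compounds

F1 | step 4 | 3-methylpentane-2,4-dione | CC(=O)C(C)C(C)=O
F2 | step 4 | (8R)-8-hydroxy-3-methylnonane-2,4,6-trione | CC(=O)C(C)C(=O)CC(=O)C[C@@H](C)O
F3 | step 4 | 5-[(2R)-2-hydroxypropyl]-2-methylbenzene-1,3-diol | Cc1c(O)cc(C[C@@H](C)O)cc1O
F4 | step 4 | 2,4-dihydroxy-6-[(2R)-2-hydroxypropyl]-3-methylbenzaldehyde | Cc1c(O)cc(C[C@@H](C)O)c(C=O)c1O
F5 | step 4 | (3R)-8-hydroxy-3,7-dimethyl-3,4-dihydro-6H-isochromen-6-one | C[C@@H]1CC2=CC(=O)C(C)=C(O)C2=CO1
F6 | step 4 | (3R,7S)-7-hydroxy-3,7-dimethyl-3,4-dihydro-6H-isochromene-6,8(7H)-dione | O[C@@]1(C)C(=O)C=C2C[C@@H](C)OC=C2C1=O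
F7 | step 3 | 2,3-dihydroxy-3-methyl-1-[(2R)-2-methyl-4-oxo-3,4-dihydro-2H-pyran-5-yl]butan-1-one | C[C@@H]1CC(=O)C(=CO1)C(=O)C(O)C(C)(C)O
F8 | step 1 | (3R)-3-hydroxy-N-methoxy-N-methylbutanamide | C[C@@H](O)CC(=O)N(C)OC
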